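**Retrosynthetic overview**
1. The C4 isobutyryl group comes from a hydroxyl-relayed O→C acyl shift off the C2 oxygen; the C2 carbinol comes from a catalytic asymmetric α-hydroxylation of a 2-prenylcyclooctane-1,3-dione.
2. The cyclooctane-1,3-dione comes from a two-carbon ring expansion of a cyclohexanone silyl enol ether (dichloroketene [2+2], then retro-aldol fragmentation).
3. The C5 quaternary centre comes from an anti-selective homoprenyl cuprate addition to a 3-methyl-4,6-diprenylcyclohexenone.
4. The C6 stereocentre (the only external source of chirality) comes from an organocatalytic Michael/aldol annulation of 5-methylhex-4-enal with methyl vinyl ketone.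
5. Ring order: cyclohexenone first, then a fused cyclobutanone, which fragments to the eight-membered ring.

**Assumptions**
- C4 and C8 are enolisable α-carbonyl centres; their natural configuration is taken to be the thermodynamic one, so both are set by equilibration in the last step.
- 5-Methylhex-4-enal and 5-bromo-2-methylpent-2-ene are treated as catalogue chemicals.
- Ring numbering of the target: C1(=O), C2(OH)(prenyl), C3(=O), C4(H)(isobutyryl), C5(Me)(homoprenyl), C6(H)(prenyl), C7H2, C8(H)(prenyl). CIP labels change along the route where substituent priorities change; no centre is inverted.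

**Route**

Step 1
Reactants: 1 5-methylhex-4-enal; 2 but-3-en-2-one (methyl vinyl ketone)
Product: 3 (R)-4-(3-methylbut-2-en-1-yl)cyclohex-2-en-1-one
Conditions: (R)-α,α-diphenylprolinol methyl ether (5 mol %), ethyl 3,4-dihydroxybenzoate (20 mol %), neat, 4 °C; then LiOH, i-PrOH, rt (one pot)
Reagents that add atoms: none (both partners are listed reactants)
Why: Enamine Michael addition, in which the catalyst's diphenyl(methoxy)methyl group shields one face of the E-enamine so MVK adds to give the (R) α-centre, followed by intramolecular aldol condensation (organocatalytic Robinson-type annulation); the γ-stereocentre survives mild LiOH.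

Step 2
Reactants: 3
Product: 4 (R)-3-methyl-4-(3-methylbut-2-en-1-yl)cyclohex-2-en-1-one
Conditions: Me2CuLi, Et2O, −78 → −40 °C; then PhS(Cl)=N-t-Bu, THF, −78 °C → rt (one pot)
Reagents that add atoms: lithium dimethylcuprate, [Li+].C[Cu-]C
Why: Gilman 1,4-addition followed by Mukaiyama dehydrogenation of the regiodefined enolate reinstalls the C2=C3 alkene with the β-methyl in place; C4 is untouched.

Step 3
Reactants: 4; 5 1-bromo-3-methylbut-2-ene (prenyl bromide)
Product: 6 (4S,6RS)-3-methyl-4,6-bis(3-methylbut-2-en-1-yl)cyclohex-2-en-1-one (C6 epimers, trans expected major; same C4 geometry as 4)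
Conditions: LDA, THF, −78 °C; then 5, DMPU, −78 → −30 °C
Reagents that add atoms: prenyl bromide (5), CC(C)=CCBr
Why: Kinetic α′-enolate alkylation of a cyclohexenone; C6 becomes the epimerisable C8 of the target, so its configuration here is immaterial.

Step 4
Reactants: 6; 7 5-bromo-2-methylpent-2-ene (as its Grignard reagent)
Product: 8 trimethyl{[(3R,4S,6RS)-3-methyl-3-(4-methylpent-3-en-1-yl)-4,6-bis(3-methylbut-2-en-1-yl)cyclohex-1-en-1-yl]oxy}silane
Conditions: 4-methylpent-3-enylMgBr (from 7, Mg), CuBr·SMe2 (20 mol %), TMSCl, HMPA, THF, −78 → −40 °C; Et3N, pentane filtration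
Reagents that add atoms: 5-bromo-2-methylpent-2-ene (7), CC(C)=CCCBr; chlorotrimethylsilane, C[Si](C)(C)Cl
Why: TMSCl-accelerated copper-catalysed conjugate addition; the C4 prenyl group sits pseudoaxial (A(1,2) strain with the 3-methyl), so the homoprenyl group adds axially anti to it, setting the quaternary centre (homoprenyl trans, methyl cis to the prenyl) and trapping the enolate regiospecifically.

Step 5
Reactants: 8; 9 dichloroacetyl chloride (dichloroketene precursor)
Product: 10 (4S,5R)-8,8-dichloro-5-methyl-5-(4-methylpent-3-en-1-yl)-2,4-bis(3-methylbut-2-en-1-yl)-1-[(trimethylsilyl)oxy]bicyclo[4.2.0]octan-7-one (cis-fused; facial isomers at C1/C6 and C2 epimers carried as a mixture)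
Conditions: 9, Et3N, hexane, rt, slow addition
Reagents that add atoms: dichloroacetyl chloride (9), O=C(Cl)C(Cl)Cl
Why: Ketene–silyl enol ether [2+2] cycloaddition, with the ketene carbonyl carbon bonding to the nucleophilic enol-ether CH and CCl2 to the siloxy carbon; the silyl enol ether far outcompetes the prenyl alkenes, and the new ring-fusion centres are erased in step 6.

Step 6
Reactants: 10
Product: 11 (5S,6S,8RS)-5-methyl-5-(4-methylpent-3-en-1-yl)-6,8-bis(3-methylbut-2-en-1-yl)cyclooctane-1,3-dione
Conditions: Zn dust, AcOH, i-PrOH/H2O, 0 °C → rt; then filter, 60 °C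
Reagents that add atoms: none
Why: Reductive dechlorination, then protodesilylation triggers strain-driven retro-aldol fragmentation of the β-siloxycyclobutanone, cleaving the ring-fusion bond (two-carbon ring expansion to the 1,3-dione).

Step 7
Reactants: 11; 5 prenyl bromide
Product: 12 (5S,6S)-5-methyl-5-(4-methylpent-3-en-1-yl)-2,6,8-tris(3-methylbut-2-en-1-yl)cyclooctane-1,3-dione (C2 and C8 epimerisable)
Conditions: 5 (1.05 equiv), K2CO3, acetone, 0 °C → rt
Reagents that add atoms: prenyl bromide (5), CC(C)=CCBr
Why: C-alkylation of the 1,3-diketone monoanion at its only doubly activated carbon with a soft allylic bromide.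

Step 8
Reactants: 12
Product: 13 (2S,5S,6S,8RS)-2-hydroxy-5-methyl-5-(4-methylpent-3-en-1-yl)-2,6,8-tris(3-methylbut-2-en-1-yl)cyclooctane-1,3-dione (2S here is the natural C2 geometry: OH on the face of the C5 methyl and C6 prenyl)
Conditions: cumene hydroperoxide (1.5 equiv), N-(9-anthracenylmethyl)cinchonidinium or -cinchoninium bromide (10 mol %, pseudo-enantiomer giving 13), 50% aq. K2HPO4, toluene, −20 °C; Na2S2O3 quench
Reagents that add atoms: cumene hydroperoxide, CC(C)(OO)c1ccccc1
Why: Proposed new method: catalyst-controlled diastereoselective α-hydroxylation of a medium-ring 2-alkyl-1,3-diketone, in which the diketonate is held as a tight ion pair (plus C9–OH hydrogen bond) with the chiral ammonium cation and attacks the hydroperoxide O–O bond (SN2 at oxygen) from the unshielded face to set the C2 carbinol; the facial sense cannot be predicted on this flexible ring, so the catalyst pseudo-enantiomer is chosen by trial; the closest known reaction type is cinchona phase-transfer/base-catalysed α-hydroxylation of cyclic β-keto esters with hydroperoxides, not yet shown for cyclooctane-1,3-diones or for overriding resident stereocentres.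

Step 9
Reactants: 13; 14 2-methylpropanoyl chloride (isobutyryl chloride)
Product: 15 Hyphenrone F, (2R,4R,5R,6S,8S)-2-hydroxy-5-methyl-4-(2-methylpropanoyl)-2,6,8-tris(3-methylbut-2-en-1-yl)-5-(4-methylpent-3-en-1-yl)cyclooctane-1,3-dione
Conditions: LiHMDS (1.0 equiv), THF, −78 °C; 14 (1.0 equiv), −78 → −40 °C; then LiHMDS (2.2 equiv), −78 → −20 °C; pH 7 buffer; then cat. Et3N, CH2Cl2, rt
Reagents that add atoms: isobutyryl chloride (14), CC(C)C(Cl)=O
Why: O-acylation of the tertiary alkoxide, then Baker–Venkataraman-type intramolecular Claisen transfer (five-membered tetrahedral intermediate) to a flanking enolate; transfer to C8 is reversible because that product is non-enolisable, whereas transfer to C4 is locked as the β-diketonate, and final mild-base equilibration sets C4 and C8 to their thermodynamic configurations.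

**Compound list**
1 | 5-methylhex-4-enal | CC(C)=CCCC=O | starting material
2 | but-3-en-2-one | CC(=O)C=C | starting material
3 | (R)-4-(3-methylbut-2-en-1-yl)cyclohex-2-en-1-one | O=C1C=C[C@@H](CC=C(C)C)CC1 | intermediate
4 | (R)-3-methyl-4-(3-methylbut-2-en-1-yl)cyclohex-2-en-1-one | O=C1C=C(C)[C@@H](CC=C(C)C)CC1 | intermediate
5 | 1-bromo-3-methylbut-2-ene | CC(C)=CCBr | starting material
6 | (4S,6RS)-3-methyl-4,6-bis(3-methylbut-2-en-1-yl)cyclohex-2-en-1-one | O=C1C=C(C)[C@@H](CC=C(C)C)CC1CC=C(C)C | intermediate
7 | 5-bromo-2-methylpent-2-ene | CC(C)=CCCBr | starting material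
8 | trimethyl{[(3R,4S,6RS)-3-methyl-3-(4-methylpent-3-en-1-yl)-4,6-bis(3-methylbut-2-en-1-yl)cyclohex-1-en-1-yl]oxy}silane | C[Si](C)(C)OC1=C[C@](C)(CCC=C(C)C)[C@@H](CC=C(C)C)CC1CC=C(C)C | intermediate
9 | dichloroacetyl chloride | O=C(Cl)C(Cl)Cl | starting material
10 | (4S,5R)-8,8-dichloro-5-methyl-5-(4-methylpent-3-en-1-yl)-2,4-bis(3-methylbut-2-en-1-yl)-1-[(trimethylsilyl)oxy]bicyclo[4.2.0]octan-7-one | C[Si](C)(C)OC12C(CC=C(C)C)C[C@H](CC=C(C)C)[C@@](C)(CCC=C(C)C)C1C(=O)C2(Cl)Cl | intermediate
11 | (5S,6S,8RS)-5-methyl-5-(4-methylpent-3-en-1-yl)-6,8-bis(3-methylbut-2-en-1-yl)cyclooctane-1,3-dione | O=C1CC(=O)C[C@](C)(CCC=C(C)C)[C@@H](CC=C(C)C)CC1CC=C(C)C | intermediate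
12 | (5S,6S)-5-methyl-5-(4-methylpent-3-en-1-yl)-2,6,8-tris(3-methylbut-2-en-1-yl)cyclooctane-1,3-dione | O=C1C(CC=C(C)C)C(=O)C[C@](C)(CCC=C(C)C)[C@@H](CC=C(C)C)CC1CC=C(C)C | intermediate
13 | (2S,5S,6S,8RS)-2-hydroxy-5-methyl-5-(4-methylpent-3-en-1-yl)-2,6,8-tris(3-methylbut-2-en-1-yl)cyclooctane-1,3-dione | O=C1[C@](O)(CC=C(C)C)C(=O)C[C@](C)(CCC=C(C)C)[C@@H](CC=C(C)C)CC1CC=C(C)C | intermediate
14 | 2-methylpropanoyl chloride | CC(C)C(Cl)=O | starting material
15 | Hyphenrone F, (2R,4R,5R,6S,8S)-2-hydroxy-5-methyl-4-(2-methylpropanoyl)-2,6,8-tris(3-methylbut-2-en-1-yl)-5-(4-methylpent-3-en-1-yl)cyclooctane-1,3-dione | CC(C)=CCC[C@]1(C)[C@@H](CC=C(C)C)C[C@H](CC=C(C)C)C(=O)[C@](O)(CC=C(C)C)C(=O)[C@H]1C(=O)C(C)C | target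

**Totals**
Total steps: 9. Longest linear sequence: 9 (fully linear).

**Three steps most likely to fail**
1. Step 8 (proposed new asymmetric hydroxylation). Risks: the catalyst may not override the facial bias of the flexible ring, and the α-hydroxy-β-diketone is prone to retro-Claisen or α-ketol shift under base. Fallback (known chemistry): drop catalysis and hydroxylate the potassium enolate with enantiopure Davis (camphorsulfonyl)oxaziridine under stoichiometric reagent control. If the ring bias still dominates, reverse the order at C2 (oxygenate 11 first, protect as the silyl ether, then C-prenylate by Pd-catalysed Tsuji–Trost allylation) so the second group enters on the preferred face and gives the opposite C2 epimer.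
2. Step 5 ([2+2] at an enol-ether carbon next to the new quaternary centre). Risk: simple C-acylation or no reaction. Fallback: expand the other ring bond. Omit step 3, quench the cuprate adduct of 4 to the ketone, form the kinetic LDA/TMSCl enol ether on the unhindered side, and run the same dichloroketene/Zn sequence to give the C8-unsubstituted analogue of 11. Then install the C8 and C2 prenyl groups via the 1,3-dione dianion and monoanion.
3. Step 9 (acyl relay). Risks: sluggish O-acylation of the hindered alkoxide, α-ketol ring contraction, or cyclodehydration of the product to a 3(2H)-furanone on acidic work-up. Fallback: protect C2–OH of 13 as the TES ether and C-acylate intermolecularly by soft enolisation (MgBr2·OEt2, i-Pr2NEt, 1-isobutyrylbenzotriazole), where only C4 acylation gives a stable magnesium β-diketonate; then remove the silyl group with buffered HF·pyridine.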